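The resorcinol ring is made last, from open-chain parts. In the target this ring carries two meta hydroxyls and two neighbouring carbon substituents, benzofuran C3 and the stereogenic diarylmethine carbon. A 1-methoxy-1,3-bis(silyloxy)butadiene and an alkynyl aryl ketone deliver exactly this pattern by (4+2) cycloaddition and loss of methanol. One operation thus forms two ring C–C bonds and the complete arene, with the aroyl carbon (the future stereocentre) beside a phenol and the crowded C3–aryl bond already in place. The precursor is a 2-aryl-6-benzyloxybenzofuran with a methyl ester at C4 and a 3-aryl-3-oxoprop-1-ynyl group at C3. McMurry ring closure and asymmetric hydroboration then finish the seven-membered ketone.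

Key step: step 11

Assumption: the stereocentre of the given structure is read as (S) (C=O > dioxygenated aryl > 4-hydroxyphenyl > H). The facial preference of IpcBH2 is assigned by analogy with 1-arylcycloalkenes, so the reagent from (+)-α-pinene is specified; the antipodal reagent from (−)-α-pinene would be taken if the ring alkene reacted with the opposite sense.

Remark on precursor design: the furan is closed by phenoxide annulation, not by electrophile-induced cyclisation of an ortho-alkynyl aryl ether. An ester ortho to the alkyne would compete as the nucleophile in the electrophilic mode and lead to an isocoumarin. The annulation also differentiates the two resorcinol oxygens without any selective alkylation.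

Step 1
Reactants: 1 methyl 3,5-dimethoxybenzoate
Product: 2 methyl 2-iodo-3,5-dimethoxybenzoate
Conditions: NIS, TFA (cat.), MeCN, rt
Reagents that add atoms: N-iodosuccinimide, O=C1CCC(=O)N1I
Why: Electrophilic aromatic iodination should attack C2 (ortho to one methoxy group, para to the other, next to the ester) in preference to the doubly flanked C4, which fixes the oxygen that later closes the furan.

Step 2
Reactants: 2 methyl 2-iodo-3,5-dimethoxybenzoate
Product: 3 methyl 3,5-dihydroxy-2-iodobenzoate
Conditions: BBr3, CH2Cl2, −78 to 0 °C; then H2O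
Reagents that add atoms: none
Why: Lewis-acid cleavage of aryl methyl ethers (bromide attacks the methyl group of the boron-complexed ether) is faster than attack on the methyl benzoate at or below 0 °C and spares the aryl iodide; both phenols may be freed because only the one beside iodine can cyclise in step 3.

Step 3
Reactants: 3 methyl 3,5-dihydroxy-2-iodobenzoate; 4 1-(benzyloxy)-4-ethynylbenzene
Product: 6 methyl 2-[4-(benzyloxy)phenyl]-6-hydroxy-1-benzofuran-4-carboxylate, via 2-alkynylresorcinol ester 5 (not isolated)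
Conditions: PdCl2(PPh3)2 (cat.), CuI (cat.), Et3N, DMF, 70 °C
Reagents that add atoms: none
Why: Sonogashira coupling is followed in the same flask by CuI- and base-assisted 5-endo-dig addition of the ortho phenoxide to the alkyne (heteroannulation); only the hydroxyl next to the former iodide can reach the triple bond, and under basic conditions the neighbouring ester cannot compete.

Step 4
Reactants: 6 methyl 2-[4-(benzyloxy)phenyl]-6-hydroxy-1-benzofuran-4-carboxylate
Product: 7 methyl 6-(benzyloxy)-2-[4-(benzyloxy)phenyl]-1-benzofuran-4-carboxylate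
Conditions: BnBr, K2CO3, DMF, rt
Reagents that add atoms: benzyl bromide, BrCc1ccccc1
Why: Williamson etherification of the single remaining phenol, which must be capped before the ring is exposed to an electrophilic iodine source.

Step 5
Reactants: 7 methyl 6-(benzyloxy)-2-[4-(benzyloxy)phenyl]-1-benzofuran-4-carboxylate
Product: 8 methyl 6-(benzyloxy)-2-[4-(benzyloxy)phenyl]-3-iodo-1-benzofuran-4-carboxylate
Conditions: NIS, MeCN/CH2Cl2, 0 °C to rt, dark
Reagents that add atoms: N-iodosuccinimide, O=C1CCC(=O)N1I
Why: Electrophilic iodination should occur at C3, the β-carbon of an aryl enol ether further activated by the 4-benzyloxyphenyl group on C2, whereas C5 and C7 are deactivated by the ester ortho and para to them.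

Step 6
Reactants: 9 4-(benzyloxy)benzaldehyde
Product: 10 1-[4-(benzyloxy)phenyl]prop-2-yn-1-ol (racemic)
Conditions: HC≡CMgBr, THF, 0 °C; then aq. NH4Cl
Reagents that add atoms: ethynylmagnesium bromide (HC≡CMgBr), C#C[Mg]Br
Why: 1,2-Addition of an alkynyl Grignard reagent to an aromatic aldehyde; the carbinol centre is racemic and is removed by oxidation in step 8.

Step 7
Reactants: 8 methyl 6-(benzyloxy)-2-[4-(benzyloxy)phenyl]-3-iodo-1-benzofuran-4-carboxylate; 10 1-[4-(benzyloxy)phenyl]prop-2-yn-1-ol
Product: 11 methyl 6-(benzyloxy)-2-[4-(benzyloxy)phenyl]-3-{3-[4-(benzyloxy)phenyl]-3-hydroxyprop-1-yn-1-yl}-1-benzofuran-4-carboxylate (racemic)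
Conditions: PdCl2(PPh3)2 (cat.), CuI (cat.), Et3N, THF, 45 °C
Reagents that add atoms: none
Why: Sonogashira coupling of a 3-iodobenzofuran with a terminal alkyne; the linear alkyne passes between the C2 aryl group and the C4 ester, and the free propargylic alcohol is tolerated at this mild temperature.

Step 8
Reactants: 11 methyl 6-(benzyloxy)-2-[4-(benzyloxy)phenyl]-3-{3-[4-(benzyloxy)phenyl]-3-hydroxyprop-1-yn-1-yl}-1-benzofuran-4-carboxylate
Product: 12 methyl 6-(benzyloxy)-2-[4-(benzyloxy)phenyl]-3-{3-[4-(benzyloxy)phenyl]-3-oxoprop-1-yn-1-yl}-1-benzofuran-4-carboxylate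
Conditions: MnO2, CH2Cl2, rt
Reagents that add atoms: none
Why: MnO2 oxidation of an alcohol that is both benzylic and propargylic; the neutral conditions leave the benzyl ethers, the ester and the base-sensitive ynone untouched.

Step 9
Reactants: 13 methyl acetoacetate
Product: 14 methyl 3-(trimethylsilyloxy)but-2-enoate
Conditions: Me3SiCl, Et3N, hexane, rt
Reagents that add atoms: chlorotrimethylsilane, C[Si](C)(C)Cl
Why: O-Silylation of the enol form of a β-keto ester under soft enolisation conditions.

Step 10
Reactants: 14 methyl 3-(trimethylsilyloxy)but-2-enoate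
Product: 15 1-methoxy-1,3-bis(trimethylsilyloxy)buta-1,3-diene (mixture of geometric isomers)
Conditions: LiN(i-Pr)2, THF, −78 °C; then Me3SiCl, −78 °C to rt
Reagents that add atoms: chlorotrimethylsilane, C[Si](C)(C)Cl
Why: γ-Deprotonation of the silyloxy crotonate gives the extended ester enolate, which is trapped on oxygen to give the ketene silyl acetal; the diene is used without chromatography.

Step 11
Reactants: 12 methyl 6-(benzyloxy)-2-[4-(benzyloxy)phenyl]-3-{3-[4-(benzyloxy)phenyl]-3-oxoprop-1-yn-1-yl}-1-benzofuran-4-carboxylate; 15 1-methoxy-1,3-bis(trimethylsilyloxy)buta-1,3-diene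
Product: 18 methyl 6-(benzyloxy)-2-[4-(benzyloxy)phenyl]-3-{2-[4-(benzyloxy)benzoyl]-3,5-dihydroxyphenyl}-1-benzofuran-4-carboxylate, via cyclohexa-1,4-diene cycloadduct 16 (not isolated), via aryl bis(trimethylsilyl) ether 17 (not isolated)
Conditions: 15 (3 equiv), toluene, 110 °C, sealed tube; then 1 M HCl, THF, rt
Reagents that add atoms: none
Why: The electron-rich diene 15 adds across the electron-poor triple bond of ynone 12 in a concerted, asynchronous (4+2) cycloaddition in which bonding between the diene CH2 terminus and the alkyne carbon on benzofuran C3 (β to the ketone) runs ahead of bonding between the ketene-acetal carbon and the α-carbon; cyclohexa-1,4-diene 16 then loses methanol by 1,4-elimination to give arene 17, and dilute acid removes both silyl groups. The closest known reaction type is the Diels–Alder benzannulation of 1-alkoxy-1,3-bis(silyloxy)buta-1,3-dienes with acetylenic ketones and esters, which gives 2-acylresorcinols after elimination. The six-membered carbocycle is closed intermolecularly, both ring bonds arising in the cycloaddition itself and not by cyclisation of a tethered chain. No lasting stereocentre is created, since the acetal carbon of 16 becomes aromatic and the aroyl carbon stays trigonal until step 16. The step needs one regiochemistry, aroyl ortho to a hydroxyl and benzofuran meta to both oxygens, and the matched polarisation secures it: the ynone β-carbon is its electrophilic site and the CH2 terminus, fed by all three oxygens, is the most nucleophilic carbon of the diene. Heating without a Lewis acid keeps the diene from adding to the ketone or ester carbonyl in a Mukaiyama-type or formal (3+3) manner, and because the C3–alkyne bond already exists no crowded biaryl coupling is required.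

Step 12
Reactants: 18 methyl 6-(benzyloxy)-2-[4-(benzyloxy)phenyl]-3-{2-[4-(benzyloxy)benzoyl]-3,5-dihydroxyphenyl}-1-benzofuran-4-carboxylate
Product: 19 methyl 6-(benzyloxy)-2-[4-(benzyloxy)phenyl]-3-{3,5-bis(benzyloxy)-2-[4-(benzyloxy)benzoyl]phenyl}-1-benzofuran-4-carboxylate
Conditions: BnBr, K2CO3, DMF, 60 °C
Reagents that add atoms: benzyl bromide, BrCc1ccccc1
Why: Williamson etherification of both phenols; warming is needed for the hydroxyl hydrogen-bonded to the ketone, and neither phenol sits ortho to the biaryl bond, so no lactone can form with the C4 ester.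

Step 13
Reactants: 19 methyl 6-(benzyloxy)-2-[4-(benzyloxy)phenyl]-3-{3,5-bis(benzyloxy)-2-[4-(benzyloxy)benzoyl]phenyl}-1-benzofuran-4-carboxylate
Product: 20 [6-(benzyloxy)-2-[4-(benzyloxy)phenyl]-3-{3,5-bis(benzyloxy)-2-[[4-(benzyloxy)phenyl](hydroxy)methyl]phenyl}-1-benzofuran-4-yl]methanol (mixture of stereoisomers)
Conditions: LiAlH4, THF, 0 °C to rt
Reagents that add atoms: none
Why: Hydride reduction of ester and ketone together, chosen because selective reduction of the ester beside a diaryl ketone is not dependable; the carbinol centre and the hindered biaryl axis give isomers that are all erased in step 14.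

Step 14
Reactants: 20 [6-(benzyloxy)-2-[4-(benzyloxy)phenyl]-3-{3,5-bis(benzyloxy)-2-[[4-(benzyloxy)phenyl](hydroxy)methyl]phenyl}-1-benzofuran-4-yl]methanol
Product: 21 6-(benzyloxy)-2-[4-(benzyloxy)phenyl]-3-{3,5-bis(benzyloxy)-2-[4-(benzyloxy)benzoyl]phenyl}-1-benzofuran-4-carbaldehyde
Conditions: Dess–Martin periodinane (3 equiv), CH2Cl2, rt; aq. NaHCO3/Na2S2O3 work-up
Reagents that add atoms: none
Why: Dess–Martin oxidation converts the primary benzylic alcohol into the aldehyde and the diarylcarbinol back into the ketone in one operation without over-oxidation.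

Step 15
Reactants: 21 6-(benzyloxy)-2-[4-(benzyloxy)phenyl]-3-{3,5-bis(benzyloxy)-2-[4-(benzyloxy)benzoyl]phenyl}-1-benzofuran-4-carbaldehyde
Product: 22 pentabenzyl cycloheptene: the aldehyde carbon (now =CH–) and the ketone carbon (now =C(4-benzyloxyphenyl)–) are joined by a double bond, closing a seven-membered ring through benzofuran C4, C3a, C3 and two adjacent carbons of the bis(benzyloxy)benzene ring
Conditions: TiCl4, Zn, pyridine, THF, reflux, slow addition of 21
Reagents that add atoms: none
Why: McMurry reaction, in which low-valent titanium couples the two carbonyl groups to a metal-bound 1,2-diolate that is deoxygenated on heating; the biaryl bond holds aldehyde and ketone close, and the ring allows only the alkene with the two ring arms cis.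

Step 16
Reactants: 22 pentabenzyl cycloheptene
Product: 24 trans-alcohol: ring CH(OH) on benzofuran C4 with (R) configuration, adjacent ring CH(4-benzyloxyphenyl) with (S) configuration, hydroxyl and 4-benzyloxyphenyl trans, via alkyl(isopinocampheyl)borane 23 (not isolated)
Conditions: IpcBH2 (from (+)-α-pinene, prepared separately), THF, −25 °C to rt; then NaOH, H2O2, 0 °C
Reagents that add atoms: hydrogen peroxide, OO
Why: Asymmetric hydroboration–oxidation of a trisubstituted aryl alkene: boron goes to the CH terminus and hydrogen to the diaryl carbon in a syn addition, the chiral isopinocampheyl group selects the alkene face and so sets the (S) diarylmethine centre, and oxidation with retention gives the (R) carbinol that is removed in step 17.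

Step 17
Reactants: 24 trans-alcohol
Product: 25 (S)-penta-O-benzylhopeafuran: ketone carbon on benzofuran C4, (S)-CH(4-benzyloxyphenyl) beside it
Conditions: Dess–Martin periodinane, CH2Cl2, 0 °C; brief cold aq. NaHCO3/Na2S2O3 work-up
Reagents that add atoms: none
Why: Dess–Martin oxidation of the secondary benzylic alcohol under non-basic conditions, so that the doubly benzylic α-carbon, which becomes acidic only once the ketone exists, is not enolised.

Step 18
Reactants: 25 (S)-penta-O-benzylhopeafuran
Product: 26 hopeafuran, (S) configuration at the CH(4-hydroxyphenyl) carbon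
Conditions: H2 (1 atm), Pd/C, EtOAc/MeOH, rt
Reagents that add atoms: none
Why: Catalytic hydrogenolysis of the five benzyl ethers under neutral conditions that do not enolise the α-aryl ketone; benzyl C–O cleavage is expected to outpace reduction of the hindered conjugated ketone, and the reaction is stopped once debenzylation is complete.

Compound list
1 | methyl 3,5-dimethoxybenzoate | COC(=O)c1cc(OC)cc(OC)c1 | starting material
2 | methyl 2-iodo-3,5-dimethoxybenzoate | COC(=O)c1cc(OC)cc(OC)c1I | intermediate
3 | methyl 3,5-dihydroxy-2-iodobenzoate | COC(=O)c1cc(O)cc(O)c1I | intermediate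
4 | 1-(benzyloxy)-4-ethynylbenzene | C#Cc1ccc(OCc2ccccc2)cc1 | starting material
5 | methyl 2-{[4-(benzyloxy)phenyl]ethynyl}-3,5-dihydroxybenzoate | COC(=O)c1cc(O)cc(O)c1C#Cc1ccc(OCc2ccccc2)cc1 | intermediate (not isolated)
6 | methyl 2-[4-(benzyloxy)phenyl]-6-hydroxy-1-benzofuran-4-carboxylate | COC(=O)c1cc(O)cc2oc(-c3ccc(OCc4ccccc4)cc3)cc12 | intermediate
7 | methyl 6-(benzyloxy)-2-[4-(benzyloxy)phenyl]-1-benzofuran-4-carboxylate | COC(=O)c1cc(OCc4ccccc4)cc2oc(-c3ccc(OCc4ccccc4)cc3)cc12 | intermediate
8 | methyl 6-(benzyloxy)-2-[4-(benzyloxy)phenyl]-3-iodo-1-benzofuran-4-carboxylate | COC(=O)c1cc(OCc4ccccc4)cc2oc(-c3ccc(OCc4ccccc4)cc3)c(I)c12 | intermediate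
9 | 4-(benzyloxy)benzaldehyde | O=Cc1ccc(OCc2ccccc2)cc1 | starting material
10 | 1-[4-(benzyloxy)phenyl]prop-2-yn-1-ol (racemic) | C#CC(O)c1ccc(OCc2ccccc2)cc1 | intermediate
11 | methyl 6-(benzyloxy)-2-[4-(benzyloxy)phenyl]-3-{3-[4-(benzyloxy)phenyl]-3-hydroxyprop-1-yn-1-yl}-1-benzofuran-4-carboxylate (racemic) | COC(=O)c1cc(OCc4ccccc4)cc2oc(-c3ccc(OCc4ccccc4)cc3)c(C#CC(O)c3ccc(OCc4ccccc4)cc3)c12 | intermediate
12 | methyl 6-(benzyloxy)-2-[4-(benzyloxy)phenyl]-3-{3-[4-(benzyloxy)phenyl]-3-oxoprop-1-yn-1-yl}-1-benzofuran-4-carboxylate | COC(=O)c1cc(OCc4ccccc4)cc2oc(-c3ccc(OCc4ccccc4)cc3)c(C#CC(=O)c3ccc(OCc4ccccc4)cc3)c12 | intermediate (key-step precursor)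
13 | methyl acetoacetate | CC(=O)CC(=O)OC | starting material
14 | methyl 3-(trimethylsilyloxy)but-2-enoate | COC(=O)C=C(C)O[Si](C)(C)C | intermediate
15 | 1-methoxy-1,3-bis(trimethylsilyloxy)buta-1,3-diene | COC(O[Si](C)(C)C)=CC(=C)O[Si](C)(C)C | intermediate
16 | methyl 6-(benzyloxy)-2-[4-(benzyloxy)phenyl]-3-{2-[4-(benzyloxy)benzoyl]-3-methoxy-3,5-bis(trimethylsilyloxy)cyclohexa-1,4-dien-1-yl}-1-benzofuran-4-carboxylate | COC(=O)c1cc(OCc4ccccc4)cc2oc(-c3ccc(OCc4ccccc4)cc3)c(C3=C(C(=O)c5ccc(OCc6ccccc6)cc5)C(OC)(O[Si](C)(C)C)C=C(O[Si](C)(C)C)C3)c12 | intermediate (not isolated)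
17 | methyl 6-(benzyloxy)-2-[4-(benzyloxy)phenyl]-3-{2-[4-(benzyloxy)benzoyl]-3,5-bis(trimethylsilyloxy)phenyl}-1-benzofuran-4-carboxylate | COC(=O)c1cc(OCc4ccccc4)cc2oc(-c3ccc(OCc4ccccc4)cc3)c(-c3cc(O[Si](C)(C)C)cc(O[Si](C)(C)C)c3C(=O)c3ccc(OCc4ccccc4)cc3)c12 | intermediate (not isolated)
18 | methyl 6-(benzyloxy)-2-[4-(benzyloxy)phenyl]-3-{2-[4-(benzyloxy)benzoyl]-3,5-dihydroxyphenyl}-1-benzofuran-4-carboxylate | COC(=O)c1cc(OCc4ccccc4)cc2oc(-c3ccc(OCc4ccccc4)cc3)c(-c3cc(O)cc(O)c3C(=O)c3ccc(OCc4ccccc4)cc3)c12 | intermediate (key-step product)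
19 | methyl 6-(benzyloxy)-2-[4-(benzyloxy)phenyl]-3-{3,5-bis(benzyloxy)-2-[4-(benzyloxy)benzoyl]phenyl}-1-benzofuran-4-carboxylate | COC(=O)c1cc(OCc4ccccc4)cc2oc(-c3ccc(OCc4ccccc4)cc3)c(-c3cc(OCc4ccccc4)cc(OCc4ccccc4)c3C(=O)c3ccc(OCc4ccccc4)cc3)c12 | intermediate
20 | [6-(benzyloxy)-2-[4-(benzyloxy)phenyl]-3-{3,5-bis(benzyloxy)-2-[[4-(benzyloxy)phenyl](hydroxy)methyl]phenyl}-1-benzofuran-4-yl]methanol (stereoisomer mixture) | OCc1cc(OCc4ccccc4)cc2oc(-c3ccc(OCc4ccccc4)cc3)c(-c3cc(OCc4ccccc4)cc(OCc4ccccc4)c3C(O)c3ccc(OCc4ccccc4)cc3)c12 | intermediate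
21 | 6-(benzyloxy)-2-[4-(benzyloxy)phenyl]-3-{3,5-bis(benzyloxy)-2-[4-(benzyloxy)benzoyl]phenyl}-1-benzofuran-4-carbaldehyde | O=Cc1cc(OCc4ccccc4)cc2oc(-c3ccc(OCc4ccccc4)cc3)c(-c3cc(OCc4ccccc4)cc(OCc4ccccc4)c3C(=O)c3ccc(OCc4ccccc4)cc3)c12 | intermediate
22 | pentabenzyl cycloheptene (seven-membered ring: =CH– on benzofuran C4, =C(4-benzyloxyphenyl)– on the bis(benzyloxy)benzene ring) | C1=C(c2ccc(OCc3ccccc3)cc2)c2c(OCc3ccccc3)cc(OCc3ccccc3)cc2-c2c(-c3ccc(OCc4ccccc4)cc3)oc3cc(OCc4ccccc4)cc1c23 | intermediate
23 | alkyl(isopinocampheyl)borane: B–H borane carrying the isopinocampheyl group and the ring carbon on benzofuran C4, hydrogen added cis to boron on the neighbouring diaryl carbon | C[C@H]1[C@H]([BH][C@H]3c4cc(OCc7ccccc7)cc5oc(-c6ccc(OCc7ccccc7)cc6)c(c45)-c4cc(OCc7ccccc7)cc(OCc7ccccc7)c4[C@@H]3c3ccc(OCc7ccccc7)cc3)C[C@@H]2C[C@H]1C2(C)C | intermediate (not isolated)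
24 | trans-alcohol: (R)-CH(OH) on benzofuran C4, (S)-CH(4-benzyloxyphenyl) beside it, five benzyl ethers | O[C@H]1c2cc(OCc5ccccc5)cc3oc(-c4ccc(OCc5ccccc5)cc4)c(c23)-c2cc(OCc5ccccc5)cc(OCc5ccccc5)c2[C@@H]1c1ccc(OCc5ccccc5)cc1 | intermediate
25 | (S)-penta-O-benzylhopeafuran | O=C1c2cc(OCc5ccccc5)cc3oc(-c4ccc(OCc5ccccc5)cc4)c(c23)-c2cc(OCc5ccccc5)cc(OCc5ccccc5)c2[C@@H]1c1ccc(OCc5ccccc5)cc1 | intermediate
26 | hopeafuran, (S) | O=C1c2cc(O)cc3oc(-c4ccc(O)cc4)c(c23)-c2cc(O)cc(O)c2[C@@H]1c1ccc(O)cc1 | target

Total step count: 18. Longest linear sequence: 15 steps (1 to 26 through steps 1–5, 7, 8 and 11–18); steps 6, 9 and 10 supply the two side branches.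

Steps most likely to fail

Step 11. The cycloaddition may be outrun by thermal decomposition or adventitious desilylation of the diene, or the diene may add in a stepwise conjugate manner without closing the ring. The cause would be that the alkyne carbon it must reach is shielded by the C2 aryl group and the C4 ester. The fallback gives up the benzannulation and builds the biaryl bond directly, setting out from iodide 8. Suzuki–Miyaura coupling with 3,5-bis(benzyloxy)phenylboronic acid (Pd(PPh3)4, K3PO4, dioxane/H2O, 90 °C) should give methyl 6-(benzyloxy)-2-[4-(benzyloxy)phenyl]-3-[3,5-bis(benzyloxy)phenyl]-1-benzofuran-4-carboxylate F1; the boronic acid is unhindered, so the coupling at C3 is less demanding than one with a fully substituted partner. Friedel–Crafts acylation of F1 with 4-(benzyloxy)benzoyl chloride and SnCl4 in CH2Cl2 at low temperature should then attack the dibenzyloxyphenyl ring at the carbon ortho to one ether, para to the other and next to the biaryl bond, not at the crowded carbon between the two ethers. The route is rejoined at keto ester 19.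

Step 16. Addition of the bulky monoalkylborane across a ring alkene that carries three aryl groups may be slow and may discriminate the two faces poorly. The fallback separates the setting of relative and absolute configuration and sets out from alkene 22. Hydroboration with the small reagent BH3·THF and oxidation (NaOH, H2O2) should give the racemic trans-alcohol F2. Esterification with (S)-2-methoxy-2-phenylacetic acid (EDC·HCl, DMAP, CH2Cl2) gives two diastereomeric esters, the (S)-O-methylmandelate of 24 F3 and the (S)-O-methylmandelate of the enantiomer of 24 F4, which are separated by chromatography or crystallisation. Hydrolysis of F3 (LiOH, THF/MeOH/H2O) is safe because the diarylmethine hydrogen is not acidic before the ketone exists. The route is rejoined at alcohol 24.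

Step 15. The reductive coupling may stop at the 1,2-diol stage, or simple reduction of the aldehyde and intermolecular coupling may compete with closure of the seven-membered ring. The fallback replaces reductive coupling by an ylide olefination and sets out from keto aldehyde 21. NaBH4 (1 equiv, THF/MeOH, −20 °C) should reduce the aldehyde and leave the hindered diaryl ketone, giving the hydroxymethyl ketone F5. PPh3·HBr in MeCN at reflux converts the electron-rich benzylic alcohol into the benzylic triphenylphosphonium bromide F6. KOt-Bu in THF at high dilution forms the ylide, which closes onto the ketone in an intramolecular Wittig reaction. The route is rejoined at alkene 22.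

Further compounds
F1 | step 11 | methyl 6-(benzyloxy)-2-[4-(benzyloxy)phenyl]-3-[3,5-bis(benzyloxy)phenyl]-1-benzofuran-4-carboxylate | COC(=O)c1cc(OCc4ccccc4)cc2oc(-c3ccc(OCc4ccccc4)cc3)c(-c3cc(OCc4ccccc4)cc(OCc4ccccc4)c3)c12
F2 | step 16 | racemic trans-alcohol (relative configuration of 24, hydroxyl and 4-benzyloxyphenyl trans) | OC1c2cc(OCc5ccccc5)cc3oc(-c4ccc(OCc5ccccc5)cc4)c(c23)-c2cc(OCc5ccccc5)cc(OCc5ccccc5)c2C1c1ccc(OCc5ccccc5)cc1
F3 | step 16 | (S)-O-methylmandelate of 24 | CO[C@H](C(=O)O[C@H]1c2cc(OCc5ccccc5)cc3oc(-c4ccc(OCc5ccccc5)cc4)c(c23)-c2cc(OCc5ccccc5)cc(OCc5ccccc5)c2[C@@H]1c1ccc(OCc5ccccc5)cc1)c1ccccc1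
F4 | step 16 | (S)-O-methylmandelate of the enantiomer of 24 | CO[C@H](C(=O)O[C@@H]1c2cc(OCc5ccccc5)cc3oc(-c4ccc(OCc5ccccc5)cc4)c(c23)-c2cc(OCc5ccccc5)cc(OCc5ccccc5)c2[C@H]1c1ccc(OCc5ccccc5)cc1)c1ccccc1
F5 | step 15 | {2-[6-(benzyloxy)-2-[4-(benzyloxy)phenyl]-4-(hydroxymethyl)-1-benzofuran-3-yl]-4,6-bis(benzyloxy)phenyl}[4-(benzyloxy)phenyl]methanone | OCc1cc(OCc4ccccc4)cc2oc(-c3ccc(OCc4ccccc4)cc3)c(-c3cc(OCc4ccccc4)cc(OCc4ccccc4)c3C(=O)c3ccc(OCc4ccccc4)cc3)c12
F6 | step 15 | benzylic triphenylphosphonium bromide of F5 (CH2P+Ph3 on benzofuran C4) | [Br-].O=C(c1ccc(OCc2ccccc2)cc1)c1c(OCc2ccccc2)cc(OCc2ccccc2)cc1-c1c(-c2ccc(OCc3ccccc3)cc2)oc2cc(OCc3ccccc3)cc(C[P+](c3ccccc3)(c3ccccc3)c3ccccc3)c12
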